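Everything rests on disconnecting the C3a–C7a and C4–C5 bonds of the tetrahydroindene (indene numbering). The cyclohexene ring, with its C6=C7 double bond opposite the ring-fusion bond and the carboxyl on C4, is a Diels–Alder retron, and the cyclopentene's C1–C2=C3 unit is the tether. One thermal intramolecular Diels–Alder reaction of an acyclic (2E,4Z,7E,9E,11E)-pentaenoic acid closes the cyclohexene and, through the shared C3a–C7a bond, the cyclopentene, which completes the skeleton; it creates both quaternary carbons and four stereocenters under control of the lone methyl-bearing stereocenter (future C1), taken from methyl (R)-3-hydroxy-2-methylpropanoate. The precursor arises by three (E)-selective olefinations, one (Z)-selective iodo-olefination and a Suzuki coupling.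

Key step: step 11

Remark: boronate 20 is taken as a purchasable building block; bicyclic compounds carry indene numbering and acyclic compounds the chain numbering of their names.

Step 1
Reactants: 1 methyl (R)-3-hydroxy-2-methylpropanoate; 2 tert-butyldimethylsilyl chloride
Product: 3 methyl (R)-3-[(tert-butyldimethylsilyl)oxy]-2-methylpropanoate
Conditions: imidazole, CH2Cl2, 0 °C → rt
Reagents that add atoms: tert-butyldimethylsilyl chloride (2), CC(C)(C)[Si](C)(C)Cl
Why: Imidazole-mediated silylation (silyl ether formation) of the primary alcohol is fast and leaves the ester and the α-stereocenter untouched.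

Step 2
Reactants: 3 methyl (R)-3-[(tert-butyldimethylsilyl)oxy]-2-methylpropanoate
Product: 4 (R)-3-[(tert-butyldimethylsilyl)oxy]-2-methylpropanal
Conditions: i-Bu2AlH, CH2Cl2, −78 °C; MeOH, then aq. Rochelle salt; used crude
Reagents that add atoms: none
Why: Partial ester reduction with i-Bu2AlH at −78 °C stops at the tetrahedral aluminium alkoxide, which collapses to the aldehyde only on work-up, so the α-stereocenter should not epimerise.

Step 3
Reactants: 4 (R)-3-[(tert-butyldimethylsilyl)oxy]-2-methylpropanal; 5 2-(triphenylphosphoranylidene)propanal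
Product: 6 (2E,4S)-5-[(tert-butyldimethylsilyl)oxy]-2,4-dimethylpent-2-enal
Conditions: toluene, 90 °C, 16 h
Reagents that add atoms: 2-(triphenylphosphoranylidene)propanal (5), CC(C=O)=P(c1ccccc1)(c1ccccc1)c1ccccc1
Why: Wittig olefination with the formyl-stabilised ylide is reversible up to the oxaphosphetane and should therefore give the (E)-trisubstituted enal, under neutral conditions that spare the α-stereocenter.

Step 4
Reactants: 6 (2E,4S)-5-[(tert-butyldimethylsilyl)oxy]-2,4-dimethylpent-2-enal; 7 2-(triphenylphosphoranylidene)butanal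
Product: 8 (2E,4E,6S)-7-[(tert-butyldimethylsilyl)oxy]-2-ethyl-4,6-dimethylhepta-2,4-dienal
Conditions: toluene, 110 °C, 36 h
Reagents that add atoms: 2-(triphenylphosphoranylidene)butanal (7), CCC(C=O)=P(c1ccccc1)(c1ccccc1)c1ccccc1
Why: A second Wittig olefination with the homologous formyl-stabilised ylide should set the new trisubstituted double bond (E) for the same reason, the dienal product being less electrophilic than the enal.

Step 5
Reactants: 8 (2E,4E,6S)-7-[(tert-butyldimethylsilyl)oxy]-2-ethyl-4,6-dimethylhepta-2,4-dienal; 9 diethyl benzylphosphonate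
Product: 11 tert-butyl{[(2S,3E,5E,7E)-6-ethyl-2,4-dimethyl-8-phenylocta-3,5,7-trien-1-yl]oxy}dimethylsilane, via diethyl [lithio(phenyl)methyl]phosphonate 10 (not isolated)
Conditions: 9, n-BuLi, THF, −78 °C; then 8, −78 °C → rt
Reagents that add atoms: diethyl benzylphosphonate (9), CCOP(=O)(Cc1ccccc1)OCC
Why: Horner–Wadsworth–Emmons olefination with the preformed benzylphosphonate anion should give the (E)-styrene because the adducts equilibrate before syn-elimination of phosphate.

Step 6
Reactants: 11 tert-butyl{[(2S,3E,5E,7E)-6-ethyl-2,4-dimethyl-8-phenylocta-3,5,7-trien-1-yl]oxy}dimethylsilane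
Product: 12 (2S,3E,5E,7E)-6-ethyl-2,4-dimethyl-8-phenylocta-3,5,7-trien-1-ol
Conditions: HF·pyridine, pyridine, THF, 0 °C → rt
Reagents that add atoms: none
Why: Fluoride-driven cleavage of the Si–O bond (silyl ether deprotection) under pyridine-buffered, non-basic conditions should free the primary alcohol without touching the triene or the allylic stereocenter.

Step 7
Reactants: 12 (2S,3E,5E,7E)-6-ethyl-2,4-dimethyl-8-phenylocta-3,5,7-trien-1-ol
Product: 13 (2S,3E,5E,7E)-6-ethyl-2,4-dimethyl-8-phenylocta-3,5,7-trienal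
Conditions: Dess–Martin periodinane, pyridine, CH2Cl2, 0 °C, 30 min; crude used at once
Reagents that add atoms: none
Why: Dess–Martin oxidation at 0 °C under pyridine buffering gives the aldehyde without strong acid or base, which should limit enolisation of the α-stereocenter that is flanked by the β,γ-double bond.

Step 8
Reactants: 13 (2S,3E,5E,7E)-6-ethyl-2,4-dimethyl-8-phenylocta-3,5,7-trienal; 14 propyltriphenylphosphonium bromide; 15 iodine
Product: 19 [(1E,3E,5E,7S,8Z)-3-ethyl-9-iodo-5,7-dimethylundeca-1,3,5,8-tetraen-1-yl]benzene, via propylidenetriphenylphosphorane 16 (not isolated), via (1-iodopropyl)triphenylphosphonium iodide 17 (not isolated), via (1-iodopropylidene)triphenylphosphorane 18 (not isolated)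
Conditions: 14, n-BuLi, THF, 0 °C; I2, −78 °C; NaN(SiMe3)2, −20 °C; then 13, −78 → −20 °C
Reagents that add atoms: propyltriphenylphosphonium bromide (14), CCC[P+](c1ccccc1)(c1ccccc1)c1ccccc1.[Br-]; iodine (15), II
Why: Wittig olefination with the non-stabilised α-iodo ylide (Stork–Zhao-type iodo-olefination) proceeds through the kinetic cis-oxaphosphetane at −78 °C and should give the (Z)-iodoalkene, with iodine cis to the chain, faster than the ylide can enolise the aldehyde.

Step 9
Reactants: 19 [(1E,3E,5E,7S,8Z)-3-ethyl-9-iodo-5,7-dimethylundeca-1,3,5,8-tetraen-1-yl]benzene; 20 ethyl (2E)-2-methyl-3-(4,4,5,5-tetramethyl-1,3,2-dioxaborolan-2-yl)prop-2-enoate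
Product: 21 ethyl (2E,4Z,6S,7E,9E,11E)-4,10-diethyl-2,6,8-trimethyl-12-phenyldodeca-2,4,7,9,11-pentaenoate
Conditions: PdCl2(dppf) (5 mol %), AsPh3, Cs2CO3, DMF/H2O, 25 °C, degassed, dark
Reagents that add atoms: ethyl (2E)-2-methyl-3-(4,4,5,5-tetramethyl-1,3,2-dioxaborolan-2-yl)prop-2-enoate (20), CCOC(=O)/C(C)=C/B1OC(C)(C)C(C)(C)O1
Why: Suzuki–Miyaura coupling of the alkenyl iodide with the alkenylboronate proceeds with retention at both sp2 carbons, so the (4Z) geometry from step 8 and the (2E) geometry of the boronate should be carried into the dienoate.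

Step 10
Reactants: 21 ethyl (2E,4Z,6S,7E,9E,11E)-4,10-diethyl-2,6,8-trimethyl-12-phenyldodeca-2,4,7,9,11-pentaenoate; 22 lithium hydroxide
Product: 23 (2E,4Z,6S,7E,9E,11E)-4,10-diethyl-2,6,8-trimethyl-12-phenyldodeca-2,4,7,9,11-pentaenoic acid
Conditions: LiOH·H2O, THF/MeOH/H2O, 20 °C; then 1 M HCl to pH 4 at 0 °C
Reagents that add atoms: lithium hydroxide (22), [Li+].[OH-]
Why: Saponification (BAc2 ester hydrolysis) is placed here, while the ester is an unhindered conjugated one, because after cyclisation it would sit on a quaternary carbon next to another quaternary carbon.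

Step 11
Reactants: 23 (2E,4Z,6S,7E,9E,11E)-4,10-diethyl-2,6,8-trimethyl-12-phenyldodeca-2,4,7,9,11-pentaenoic acid
Product: 24 24-nor-spiculoic acid B, (1R,3aR,4R,5S,7aS)-3,5-diethyl-1,4,7-trimethyl-5-[(E)-2-phenylethenyl]-3a,4,5,7a-tetrahydro-1H-indene-4-carboxylic acid
Conditions: toluene (0.005 M), BHT (5 mol %), 90 °C, sealed tube, argon, dark
Reagents that add atoms: none
Why: On heating, the (7E,9E)-diene C7=C8–C9=C10 of 23 adds across its own C2=C3 bond in a concerted, asynchronous, suprafacial [4+2] cycloaddition (type 1 intramolecular Diels–Alder reaction), the closest known reaction type being the thermal cyclisation of (E)-1,3,8-nonatrienoic acid derivatives to trans-fused hydrindenes. The cyclohexene ring closes in the [4+2] mode by the new bonds C3–C7 and C2–C10 (C3a–C7a and C4–C5 of 24), and the cyclopentene ring closes in the same event by the C3–C7 bond alone, the (4Z)-double bond of the three-carbon tether holding C3 over C7 and becoming C2=C3 of 24. C4 and C3a take their relative configuration from the (2E)-dienophile geometry (methyl cis to the cyclopentene carbon C3), C5 takes its configuration from the (9E)-geometry (ethyl inside, styryl outside), and the trans ring fusion at C3a/C7a together with the relation between the diene-derived and dienophile-derived centers follows from the endo transition state, with the carboxyl under the diene and the tether anti. The absolute sense of all four new centers is dictated by the C6 stereocenter (C1 of 24), because allylic 1,3-strain with the C8 methyl keeps H6 in the diene plane, so that the tether can reach only the diene face that leaves the C1 methyl cis to H7a. The step needs endo over exo and this facial selectivity, which should be secured by secondary orbital overlap of the carboxyl with the diene, by the anti preference of a three-atom tether on an (E)-activated dienophile and by the A(1,3) bias, while the regiochemistry is fixed by the tether. High dilution, a radical inhibitor and the lowest workable temperature should hold back intermolecular cycloaddition and a [1,5]-hydrogen shift within the (Z)-dienoic acid.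

Compound list
1 | methyl (R)-3-hydroxy-2-methylpropanoate | OC[C@@H](C)C(=O)OC | starting material
2 | tert-butyldimethylsilyl chloride | CC(C)(C)[Si](C)(C)Cl | starting material
3 | methyl (R)-3-[(tert-butyldimethylsilyl)oxy]-2-methylpropanoate | CC(C)(C)[Si](C)(C)OC[C@@H](C)C(=O)OC | intermediate
4 | (R)-3-[(tert-butyldimethylsilyl)oxy]-2-methylpropanal | CC(C)(C)[Si](C)(C)OC[C@@H](C)C=O | intermediate
5 | 2-(triphenylphosphoranylidene)propanal | CC(C=O)=P(c1ccccc1)(c1ccccc1)c1ccccc1 | starting material
6 | (2E,4S)-5-[(tert-butyldimethylsilyl)oxy]-2,4-dimethylpent-2-enal | CC(C)(C)[Si](C)(C)OC[C@@H](C)/C=C(C)/C=O | intermediate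
7 | 2-(triphenylphosphoranylidene)butanal | CCC(C=O)=P(c1ccccc1)(c1ccccc1)c1ccccc1 | starting material
8 | (2E,4E,6S)-7-[(tert-butyldimethylsilyl)oxy]-2-ethyl-4,6-dimethylhepta-2,4-dienal | CC(C)(C)[Si](C)(C)OC[C@@H](C)/C=C(C)/C=C(CC)/C=O | intermediate
9 | diethyl benzylphosphonate | CCOP(=O)(Cc1ccccc1)OCC | starting material
10 | diethyl [lithio(phenyl)methyl]phosphonate | [Li+].CCOP(=O)([CH-]c1ccccc1)OCC | intermediate
11 | tert-butyl{[(2S,3E,5E,7E)-6-ethyl-2,4-dimethyl-8-phenylocta-3,5,7-trien-1-yl]oxy}dimethylsilane | CC(C)(C)[Si](C)(C)OC[C@@H](C)/C=C(C)/C=C(CC)/C=C/c1ccccc1 | intermediate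
12 | (2S,3E,5E,7E)-6-ethyl-2,4-dimethyl-8-phenylocta-3,5,7-trien-1-ol | OC[C@@H](C)/C=C(C)/C=C(CC)/C=C/c1ccccc1 | intermediate
13 | (2S,3E,5E,7E)-6-ethyl-2,4-dimethyl-8-phenylocta-3,5,7-trienal | O=C[C@@H](C)/C=C(C)/C=C(CC)/C=C/c1ccccc1 | intermediate
14 | propyltriphenylphosphonium bromide | CCC[P+](c1ccccc1)(c1ccccc1)c1ccccc1.[Br-] | starting material
15 | iodine | II | starting material
16 | propylidenetriphenylphosphorane | CCC=P(c1ccccc1)(c1ccccc1)c1ccccc1 | intermediate
17 | (1-iodopropyl)triphenylphosphonium iodide | CCC(I)[P+](c1ccccc1)(c1ccccc1)c1ccccc1.[I-] | intermediate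
18 | (1-iodopropylidene)triphenylphosphorane | CCC(I)=P(c1ccccc1)(c1ccccc1)c1ccccc1 | intermediate
19 | [(1E,3E,5E,7S,8Z)-3-ethyl-9-iodo-5,7-dimethylundeca-1,3,5,8-tetraen-1-yl]benzene | CC/C(I)=C/[C@@H](C)/C=C(C)/C=C(CC)/C=C/c1ccccc1 | intermediate
20 | ethyl (2E)-2-methyl-3-(4,4,5,5-tetramethyl-1,3,2-dioxaborolan-2-yl)prop-2-enoate | CCOC(=O)/C(C)=C/B1OC(C)(C)C(C)(C)O1 | starting material
21 | ethyl (2E,4Z,6S,7E,9E,11E)-4,10-diethyl-2,6,8-trimethyl-12-phenyldodeca-2,4,7,9,11-pentaenoate | CCOC(=O)/C(C)=C/C(CC)=C\[C@@H](C)/C=C(C)/C=C(CC)/C=C/c1ccccc1 | intermediate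
22 | lithium hydroxide | [Li+].[OH-] | starting material
23 | (2E,4Z,6S,7E,9E,11E)-4,10-diethyl-2,6,8-trimethyl-12-phenyldodeca-2,4,7,9,11-pentaenoic acid | OC(=O)/C(C)=C/C(CC)=C\[C@@H](C)/C=C(C)/C=C(CC)/C=C/c1ccccc1 | intermediate
24 | 24-nor-spiculoic acid B, (1R,3aR,4R,5S,7aS)-3,5-diethyl-1,4,7-trimethyl-5-[(E)-2-phenylethenyl]-3a,4,5,7a-tetrahydro-1H-indene-4-carboxylic acid | CCC1=C[C@@H](C)[C@@H]2C(C)=C[C@@](/C=C/c3ccccc3)(CC)[C@](C)(C(=O)O)[C@@H]12 | target

Total step count: 11. Longest linear sequence: 11 steps (1 to 24).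

Steps most likely to fail

Step 11. The cycloaddition may pass in part through the exo (cis-fused) or the wrong-face transition state, or the (Z)-dienoic acid may shift a hydrogen from C6 before it cyclises. The fallback sets out from ester 21 and activates the dienophile as an aldehyde under Lewis acid at low temperature. i-Bu2AlH (CH2Cl2, −78 °C) would give (2E,4Z,6S,7E,9E,11E)-4,10-diethyl-2,6,8-trimethyl-12-phenyldodeca-2,4,7,9,11-pentaen-1-ol F1. MnO2 (CH2Cl2, rt) would oxidise it to (2E,4Z,6S,7E,9E,11E)-4,10-diethyl-2,6,8-trimethyl-12-phenyldodeca-2,4,7,9,11-pentaenal F2. Me2AlCl (CH2Cl2, −78 → −20 °C) would promote the intramolecular Diels–Alder reaction to (1R,3aR,4R,5S,7aS)-3,5-diethyl-1,4,7-trimethyl-5-[(E)-2-phenylethenyl]-3a,4,5,7a-tetrahydro-1H-indene-4-carbaldehyde F3. Pinnick oxidation (NaClO2, NaH2PO4, 2-methylbut-2-ene, t-BuOH/H2O) would come back to the route at target 24.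

Step 8. The basic ylide may enolise the aldehyde, with loss of configuration at C2 or migration of the C3=C4 bond into conjugation, and incomplete iodination of the ylide would erode the yield of (Z)-iodide. The fallback sets out from aldehyde 13 and uses a far less basic phosphonate anion. Still–Gennari olefination with methyl 2-[bis(2,2,2-trifluoroethoxy)phosphoryl]butanoate (KN(SiMe3)2, 18-crown-6, THF, −78 °C) would give methyl (2Z,4S,5E,7E,9E)-2,8-diethyl-4,6-dimethyl-10-phenyldeca-2,5,7,9-tetraenoate F4. i-Bu2AlH would reduce it to (2Z,4S,5E,7E,9E)-2,8-diethyl-4,6-dimethyl-10-phenyldeca-2,5,7,9-tetraen-1-ol F5. MnO2 would give (2Z,4S,5E,7E,9E)-2,8-diethyl-4,6-dimethyl-10-phenyldeca-2,5,7,9-tetraenal F6. Wittig olefination with ethyl 2-(triphenylphosphoranylidene)propanoate (CH2Cl2, 25 °C) would come back to the route at ester 21.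

Step 4. The weakly nucleophilic formyl ylide may add too slowly to the hindered, conjugated aldehyde, and long heating invites further homologation and loss of double-bond geometry. The fallback sets out from enal 6 and uses the more nucleophilic ester ylide followed by redox adjustment. Wittig olefination with ethyl 2-(triphenylphosphoranylidene)butanoate (toluene, 80 °C) would give ethyl (2E,4E,6S)-7-[(tert-butyldimethylsilyl)oxy]-2-ethyl-4,6-dimethylhepta-2,4-dienoate F7. i-Bu2AlH would reduce it to (2E,4E,6S)-7-[(tert-butyldimethylsilyl)oxy]-2-ethyl-4,6-dimethylhepta-2,4-dien-1-ol F8. MnO2 would come back to the route at dienal 8.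

Further compounds
F1 | step 11 | (2E,4Z,6S,7E,9E,11E)-4,10-diethyl-2,6,8-trimethyl-12-phenyldodeca-2,4,7,9,11-pentaen-1-ol | OC/C(C)=C/C(CC)=C\[C@@H](C)/C=C(C)/C=C(CC)/C=C/c1ccccc1
F2 | step 11 | (2E,4Z,6S,7E,9E,11E)-4,10-diethyl-2,6,8-trimethyl-12-phenyldodeca-2,4,7,9,11-pentaenal | O=C/C(C)=C/C(CC)=C\[C@@H](C)/C=C(C)/C=C(CC)/C=C/c1ccccc1
F3 | step 11 | (1R,3aR,4R,5S,7aS)-3,5-diethyl-1,4,7-trimethyl-5-[(E)-2-phenylethenyl]-3a,4,5,7a-tetrahydro-1H-indene-4-carbaldehyde | CCC1=C[C@@H](C)[C@@H]2C(C)=C[C@@](/C=C/c3ccccc3)(CC)[C@](C)(C=O)[C@@H]12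
F4 | step 8 | methyl (2Z,4S,5E,7E,9E)-2,8-diethyl-4,6-dimethyl-10-phenyldeca-2,5,7,9-tetraenoate | COC(=O)/C(CC)=C\[C@@H](C)/C=C(C)/C=C(CC)/C=C/c1ccccc1
F5 | step 8 | (2Z,4S,5E,7E,9E)-2,8-diethyl-4,6-dimethyl-10-phenyldeca-2,5,7,9-tetraen-1-ol | OC/C(CC)=C\[C@@H](C)/C=C(C)/C=C(CC)/C=C/c1ccccc1
F6 | step 8 | (2Z,4S,5E,7E,9E)-2,8-diethyl-4,6-dimethyl-10-phenyldeca-2,5,7,9-tetraenal | O=C/C(CC)=C\[C@@H](C)/C=C(C)/C=C(CC)/C=C/c1ccccc1
F7 | step 4 | ethyl (2E,4E,6S)-7-[(tert-butyldimethylsilyl)oxy]-2-ethyl-4,6-dimethylhepta-2,4-dienoate | CC(C)(C)[Si](C)(C)OC[C@@H](C)/C=C(C)/C=C(CC)/C(=O)OCC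
F8 | step 4 | (2E,4E,6S)-7-[(tert-butyldimethylsilyl)oxy]-2-ethyl-4,6-dimethylhepta-2,4-dien-1-ol | CC(C)(C)[Si](C)(C)OC[C@@H](C)/C=C(C)/C=C(CC)/CO
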